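**Retrosynthetic overview**
1. Target 23 ⇐ desilylation of 22 ⇐ acyclic bromo-enal 19: one chromium-mediated operation forms C6–C7, closing the ten-membered carbocycle, and the resulting alkoxide lactonises to the cis-fused α-methylene lactone (two rings, C6 and C7 set, on a chain that already carries the oxirane, the furoate and C1/C3/C8/C10).
2. 19 ⇐ dialdehyde 17 + methyl propiolate (C11–C13) ⇐ bis-PMB epoxide 15 (Shi epoxidation sets C1/C10 on the open chain).
3. 15 ⇐ enone 12 (CBS reduction sets C3; furoate on C8) ⇐ aldehyde 9 + (Z)-vinyl iodide 4 (Nozaki–Hiyama–Kishi, C3–C4).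
4. 9 ⇐ (R)-glycidyl PMB ether 5 + acetylide (C10, C1) + AlMe3 (C14) + ethylene oxide (C2, C3); 4 ⇐ but-2-yn-1-ol 1.
5. Ring order: oxirane (step 11), then carbocycle and lactone together (step 16).

Assumption: atoms carry germacrane numbers (ring C1–C10, C11–C13 lactone/methylene, C14 on C10, C15 on C4); the SMILES is read as 1R,3S,6S,7R,8R,10R, 4Z with a cis-fused lactone (H6/H7 cis); (R)-glycidyl 4-methoxybenzyl ether 5 is taken as a commercial chiral-pool material.

**Route**

Step 1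
Reactants: 1 but-2-yn-1-ol
Product: 3 (2Z)-3-iodobut-2-en-1-ol, via sodium alkenylalanate 2 (not isolated)
Conditions: NaAlH2(OCH2CH2OCH3)2, THF, 0 °C to rt; then I2, −78 °C to rt
Reagents that add atoms: iodine, II
Why: trans-hydroalumination of the propargylic alcohol through the cyclic alkoxyalanate puts Al on C3 cis to CH2O, and iodinolysis with retention gives the Z vinyl iodide that later becomes the 4Z ring alkene (Red-Al hydroalumination–iodination).

Step 2
Reactants: 3 (2Z)-3-iodobut-2-en-1-ol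
Product: 4 4-methoxybenzyl ether of 3
Conditions: NaH, 4-methoxybenzyl chloride, Bu4NI (cat.), THF, 0 °C to rt
Reagents that add atoms: 4-methoxybenzyl chloride, COc1ccc(CCl)cc1
Why: Williamson etherification of the allylic alkoxide; the vinyl iodide and its geometry are untouched.

Step 3
Reactants: 5 (2R)-2-{[(4-methoxybenzyl)oxy]methyl}oxirane
Product: 6 (2R)-1-[(4-methoxybenzyl)oxy]pent-4-yn-2-ol
Conditions: LiC≡CH·H2NCH2CH2NH2, DMSO, rt
Reagents that add atoms: lithium acetylide (ethylenediamine complex), [Li]C#C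
Why: SN2 opening of the terminal epoxide at CH2 by the acetylide; the C8 stereocentre (R, chiral pool) is not touched.

Step 4
Reactants: 6 (2R)-1-[(4-methoxybenzyl)oxy]pent-4-yn-2-ol
Product: 8 (2R,4E)-1-[(4-methoxybenzyl)oxy]-4-methylhept-4-ene-2,7-diol, via alkenyldimethylalane 7 (not isolated)
Conditions: AlMe3 (3 equiv), Cp2ZrCl2 (25 mol %), CH2Cl2, 0 °C to rt; then n-BuLi, THF, −78 °C; ethylene oxide, −78 to 0 °C
Reagents that add atoms: trimethylaluminium, C[Al](C)C; ethylene oxide, C1CO1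
Why: Negishi zirconium-catalysed syn-carboalumination puts Me on the internal and Al on the terminal alkyne carbon, giving only the E trisubstituted C1=C10 alkene, and the derived alanate opens ethylene oxide to add C2–C3.

Step 5
Reactants: 8 (2R,4E)-1-[(4-methoxybenzyl)oxy]-4-methylhept-4-ene-2,7-diol
Product: 9 (3E,6R)-6-hydroxy-7-[(4-methoxybenzyl)oxy]-4-methylhept-3-enal
Conditions: TEMPO (10 mol %), PhI(OAc)2, CH2Cl2, rt
Reagents that add atoms: none
Why: the TEMPO/PhI(OAc)2 oxidation takes the primary alcohol to the aldehyde and leaves the secondary C8 hydroxyl, under conditions mild enough for a β,γ-unsaturated aldehyde.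

Step 6
Reactants: 9 (3E,6R)-6-hydroxy-7-[(4-methoxybenzyl)oxy]-4-methylhept-3-enal; 4 4-methoxybenzyl ether of (2Z)-3-iodobut-2-en-1-ol
Product: 10 (2Z,6E,9R)-1,10-bis[(4-methoxybenzyl)oxy]-3,7-dimethyldeca-2,6-diene-4,9-diol (both C4 epimers; C4 here is C3 of the target)
Conditions: CrCl2 (4 equiv), NiCl2 (2 mol %), DMSO, rt
Reagents that add atoms: none
Why: Nozaki–Hiyama–Kishi coupling forms C3–C4 with retention of the Z geometry under neutral conditions that tolerate the free hydroxyl and do not conjugate the aldehyde; the unselective C3 centre is erased in step 7.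

Step 7
Reactants: 10 diol (C3 epimers)
Product: 11 (2Z,6E,9R)-9-hydroxy-1,10-bis[(4-methoxybenzyl)oxy]-3,7-dimethyldeca-2,6-dien-4-one
Conditions: MnO2, CH2Cl2, rt
Reagents that add atoms: none
Why: MnO2 oxidises only the allylic C3 alcohol (chemoselective allylic oxidation), which also tells the two secondary hydroxyls apart.

Step 8
Reactants: 11 hydroxy enone
Product: 12 (2R,4E,8Z)-1,10-bis[(4-methoxybenzyl)oxy]-4,8-dimethyl-7-oxodeca-4,8-dien-2-yl furan-3-carboxylate
Conditions: furan-3-carbonyl chloride, pyridine, DMAP (cat.), CH2Cl2, 0 °C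
Reagents that add atoms: furan-3-carbonyl chloride, O=C(Cl)c1ccoc1
Why: acylation of the only free hydroxyl (C8) with retention; weak base and low temperature keep the skipped enone from conjugating.

Step 9
Reactants: 12 furoate enone
Product: 13 (2R,4E,7S,8Z)-7-hydroxy-1,10-bis[(4-methoxybenzyl)oxy]-4,8-dimethyldeca-4,8-dien-2-yl furan-3-carboxylate
Conditions: (R)-2-methyl-CBS-oxazaborolidine (20 mol %), catecholborane, toluene, −78 °C
Reagents that add atoms: none
Why: Corey–Bakshi–Shibata reduction in which the α-branched alkenyl group is the large substituent, so the (R)-catalyst delivers hydride to give the 3S allylic alcohol (reagent control), without touching ester or alkenes.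

Step 10
Reactants: 13 allylic alcohol
Product: 14 7-O-tert-butyldimethylsilyl ether of 13 (C3–OTBS in target numbering)
Conditions: TBSOTf, 2,6-lutidine, CH2Cl2, −78 °C
Reagents that add atoms: tert-butyldimethylsilyl triflate, CC(C)(C)[Si](C)(C)OS(=O)(=O)C(F)(F)F
Why: silylation of the only free hydroxyl, needed so that the later Z-4-hydroxy-enal cannot close to a lactol or furan.

Step 11
Reactants: 14 silyl ether
Product: 15 (2R,4R,5R,7S,8Z)-7-[(tert-butyldimethylsilyl)oxy]-4,5-epoxy-1,10-bis[(4-methoxybenzyl)oxy]-4,8-dimethyldec-8-en-2-yl furan-3-carboxylate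
Conditions: Shi ketone (D-fructose-derived, 30 mol %), KHSO5 (as Oxone), K2CO3, Bu4NHSO4, MeCN/CH2(OMe)2/aq. Na2B4O7 buffer, 0 °C
Reagents that add atoms: potassium peroxymonosulfate, [K+].[O-]S(=O)(=O)OO
Why: Shi asymmetric epoxidation, where the chiral dioxirane attacks the electron-rich E-trisubstituted C1=C10 alkene through the spiro transition state to give the 1R,10R oxirane, while the Z alkene flanked by two allylic C–O bonds is deactivated.

Step 12
Reactants: 15 epoxide
Product: 16 (2R,4R,5R,7S,8Z)-7-[(tert-butyldimethylsilyl)oxy]-4,5-epoxy-1,10-dihydroxy-4,8-dimethyldec-8-en-2-yl furan-3-carboxylate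
Conditions: DDQ, CH2Cl2/pH 7 phosphate buffer, 0 °C; used crude
Reagents that add atoms: none
Why: oxidative cleavage of both PMB ethers by DDQ under buffered conditions that spare epoxide, silyl ether and furoate; the crude diol is used at once to avoid O8→O7 furoyl migration.

Step 13
Reactants: 16 diol
Product: 17 (2R,4R,5R,7S,8Z)-7-[(tert-butyldimethylsilyl)oxy]-4,5-epoxy-4,8-dimethyl-1,10-dioxodec-8-en-2-yl furan-3-carboxylate
Conditions: Dess–Martin periodinane, NaHCO3, CH2Cl2, 0 °C to rt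
Reagents that add atoms: none
Why: buffered Dess–Martin oxidation of both primary alcohols gives the C7 α-acyloxy aldehyde and the C6 (Z)-enal without Z/E isomerisation or epimerisation at C8.

Step 14
Reactants: 17 dialdehyde
Product: 18 methyl (4R,6R,7R,9S,10Z)-9-[(tert-butyldimethylsilyl)oxy]-6,7-epoxy-4-(furan-3-carbonyloxy)-3-hydroxy-6,10-dimethyl-2-methylidene-12-oxododec-10-enoate (C3 epimers; C3 here is C7 of the target)
Conditions: iBu2AlH (1.1 equiv), N-methylmorpholine N-oxide, methyl propiolate (1.2 equiv), THF, 0 °C; then 17, −20 °C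
Reagents that add atoms: methyl propiolate, C#CC(=O)OC
Why: hydroalumination of methyl propiolate gives the α-(methoxycarbonyl)vinylalane, which adds 1,2 to the more electrophilic, unhindered α-acyloxy aldehyde and not to the β,β-disubstituted enal (vinylalumination, a non-basic Morita–Baylis–Hillman surrogate); the new carbinol centre is lost in step 15.

Step 15
Reactants: 18 hydroxy ester
Product: 19 methyl (2Z,4R,6R,7R,9S,10Z)-2-(bromomethyl)-9-[(tert-butyldimethylsilyl)oxy]-6,7-epoxy-4-(furan-3-carbonyloxy)-6,10-dimethyl-12-oxododeca-2,10-dienoate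
Conditions: NBS, Me2S, CH2Cl2, −40 to 0 °C
Reagents that add atoms: N-bromosuccinimide, O=C1CCC(=O)N1Br
Why: Corey–Kim-type activation of the allylic alcohol followed by SN2′ attack of bromide gives the thermodynamically preferred (Z)-2-(bromomethyl)enoate (C8 trans to the ester) without acid, so epoxide and enal survive.

Step 16
Reactants: 19 bromo-enal
Product: 22 3-O-TBS ether of target 23, via allylchromium dichloride 20 (not isolated), via chromium dichloride alkoxide 21 (not isolated)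
Conditions: CrCl2 (6 equiv), THF, rt, syringe-pump addition of 19 (final 2 mM); aq. NH4Cl
Reagents that add atoms: none
Why: intramolecular Nozaki–Hiyama (chromium Barbier) allylation–lactonisation, in which the Z γ-substituted 2-(methoxycarbonyl)allylchromium attacks the enal through a closed chair transition state (syn adduct, hence the cis lactone, C6 S) on the face anti to C9 with H8 eclipsing the alkene (A1,3 strain, C7 R), closing the ten-membered ring, and the alkoxide then lactonises on the neighbouring methyl ester in the same flask.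

Step 17
Reactants: 22 3-O-TBS ether of the target
Product: 23 (1R,3S,4Z,6S,7R,8R,10R)-1,10-epoxy-8-(furan-3-carbonyloxy)-3-hydroxygermacra-4,11(13)-dien-12,6-olide (CNP0390850.1)
Conditions: HF·pyridine, pyridine, THF, 0 °C to rt
Reagents that add atoms: none
Why: buffered fluoride desilylation of the allylic silyl ether, mild enough for the trisubstituted epoxide, the α-methylene lactone and the furoate.

**Compound list**
1 | but-2-yn-1-ol | CC#CCO | starting material
2 | sodium bis(2-methoxyethoxy) cyclic alkenylalanate of 1 (Al on C3, O–Al ring) | [Na+].CC1=CCO[Al-]1(OCCOC)OCCOC | intermediate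
3 | (2Z)-3-iodobut-2-en-1-ol | C/C(I)=C/CO | intermediate
4 | 1-({[(2Z)-3-iodobut-2-en-1-yl]oxy}methyl)-4-methoxybenzene | C/C(I)=C/COCc1ccc(OC)cc1 | intermediate
5 | (2R)-2-{[(4-methoxybenzyl)oxy]methyl}oxirane | C1[C@@H](O1)COCc1ccc(OC)cc1 | starting material
6 | (2R)-1-[(4-methoxybenzyl)oxy]pent-4-yn-2-ol | C#CC[C@@H](O)COCc1ccc(OC)cc1 | intermediate
7 | (E)-alkenyldimethylalane of 6 (Me on C10, AlMe2 on C1, C8–O–AlMe2) | C/C(=C\[Al](C)C)C[C@@H](O[Al](C)C)COCc1ccc(OC)cc1 | intermediate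
8 | (2R,4E)-1-[(4-methoxybenzyl)oxy]-4-methylhept-4-ene-2,7-diol | C/C(=C\CCO)C[C@@H](O)COCc1ccc(OC)cc1 | intermediate
9 | (3E,6R)-6-hydroxy-7-[(4-methoxybenzyl)oxy]-4-methylhept-3-enal | C/C(=C\CC=O)C[C@@H](O)COCc1ccc(OC)cc1 | intermediate
10 | (2Z,6E,9R)-1,10-bis[(4-methoxybenzyl)oxy]-3,7-dimethyldeca-2,6-diene-4,9-diol, C4 epimers | COc1ccc(COC/C=C(/C)C(O)C/C=C(\C)C[C@@H](O)COCc2ccc(OC)cc2)cc1 | intermediate
11 | (2Z,6E,9R)-9-hydroxy-1,10-bis[(4-methoxybenzyl)oxy]-3,7-dimethyldeca-2,6-dien-4-one | COc1ccc(COC/C=C(/C)C(=O)C/C=C(\C)C[C@@H](O)COCc2ccc(OC)cc2)cc1 | intermediate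
12 | (2R,4E,8Z)-1,10-bis[(4-methoxybenzyl)oxy]-4,8-dimethyl-7-oxodeca-4,8-dien-2-yl furan-3-carboxylate | COc1ccc(COC/C=C(/C)C(=O)C/C=C(\C)C[C@@H](OC(=O)c3ccoc3)COCc2ccc(OC)cc2)cc1 | intermediate
13 | (2R,4E,7S,8Z)-7-hydroxy-1,10-bis[(4-methoxybenzyl)oxy]-4,8-dimethyldeca-4,8-dien-2-yl furan-3-carboxylate | COc1ccc(COC/C=C(/C)[C@@H](O)C/C=C(\C)C[C@@H](OC(=O)c3ccoc3)COCc2ccc(OC)cc2)cc1 | intermediate
14 | (2R,4E,7S,8Z)-7-[(tert-butyldimethylsilyl)oxy]-1,10-bis[(4-methoxybenzyl)oxy]-4,8-dimethyldeca-4,8-dien-2-yl furan-3-carboxylate | COc1ccc(COC/C=C(/C)[C@@H](O[Si](C)(C)C(C)(C)C)C/C=C(\C)C[C@@H](OC(=O)c3ccoc3)COCc2ccc(OC)cc2)cc1 | intermediate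
15 | (2R,4R,5R,7S,8Z)-7-[(tert-butyldimethylsilyl)oxy]-4,5-epoxy-1,10-bis[(4-methoxybenzyl)oxy]-4,8-dimethyldec-8-en-2-yl furan-3-carboxylate | COc1ccc(COC/C=C(/C)[C@@H](O[Si](C)(C)C(C)(C)C)C[C@H]3O[C@]3(C)C[C@@H](OC(=O)c4ccoc4)COCc2ccc(OC)cc2)cc1 | intermediate
16 | (2R,4R,5R,7S,8Z)-7-[(tert-butyldimethylsilyl)oxy]-4,5-epoxy-1,10-dihydroxy-4,8-dimethyldec-8-en-2-yl furan-3-carboxylate | OC/C=C(/C)[C@@H](O[Si](C)(C)C(C)(C)C)C[C@H]1O[C@]1(C)C[C@@H](OC(=O)c1ccoc1)CO | intermediate
17 | (2R,4R,5R,7S,8Z)-7-[(tert-butyldimethylsilyl)oxy]-4,5-epoxy-4,8-dimethyl-1,10-dioxodec-8-en-2-yl furan-3-carboxylate | O=C/C=C(/C)[C@@H](O[Si](C)(C)C(C)(C)C)C[C@H]1O[C@]1(C)C[C@@H](OC(=O)c1ccoc1)C=O | intermediate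
18 | methyl (4R,6R,7R,9S,10Z)-9-[(tert-butyldimethylsilyl)oxy]-6,7-epoxy-4-(furan-3-carbonyloxy)-3-hydroxy-6,10-dimethyl-2-methylidene-12-oxododec-10-enoate, C3 epimers | O=C/C=C(/C)[C@@H](O[Si](C)(C)C(C)(C)C)C[C@H]1O[C@]1(C)C[C@@H](OC(=O)c1ccoc1)C(O)C(=C)C(=O)OC | intermediate
19 | methyl (2Z,4R,6R,7R,9S,10Z)-2-(bromomethyl)-9-[(tert-butyldimethylsilyl)oxy]-6,7-epoxy-4-(furan-3-carbonyloxy)-6,10-dimethyl-12-oxododeca-2,10-dienoate | O=C/C=C(/C)[C@@H](O[Si](C)(C)C(C)(C)C)C[C@H]1O[C@]1(C)C[C@@H](OC(=O)c1ccoc1)/C=C(/C(=O)OC)CBr | intermediate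
20 | allylchromium dichloride from 19 (CrCl2 in place of Br) | O=C/C=C(/C)[C@@H](O[Si](C)(C)C(C)(C)C)C[C@H]1O[C@]1(C)C[C@@H](OC(=O)c1ccoc1)/C=C(/C(=O)OC)C[Cr](Cl)Cl | intermediate
21 | chromium dichloride alkoxide of the ring-closed hydroxy ester (ten-membered carbocycle, C6–O–CrCl2, C7–C(=CH2)CO2Me; 6S,7R) | Cl[Cr](Cl)O[C@H]1/C=C(/C)[C@@H](O[Si](C)(C)C(C)(C)C)C[C@H]2O[C@]2(C)C[C@@H](OC(=O)c2ccoc2)[C@H]1C(=C)C(=O)OC | intermediate
22 | (1R,3S,4Z,6S,7R,8R,10R)-3-[(tert-butyldimethylsilyl)oxy]-1,10-epoxy-8-(furan-3-carbonyloxy)germacra-4,11(13)-dien-12,6-olide | C=C1C(=O)O[C@H]2/C=C(/C)[C@@H](O[Si](C)(C)C(C)(C)C)C[C@H]3O[C@]3(C)C[C@@H](OC(=O)c3ccoc3)[C@@H]12 | intermediate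
23 | (1R,3S,4Z,6S,7R,8R,10R)-1,10-epoxy-8-(furan-3-carbonyloxy)-3-hydroxygermacra-4,11(13)-dien-12,6-olide | C=C1C(=O)O[C@H]2/C=C(/C)[C@@H](O)C[C@H]3O[C@]3(C)C[C@@H](OC(=O)c3ccoc3)[C@@H]12 | target

**Step count and risks**
Total steps: 17. Longest linear sequence: 15 (steps 3–17, from 5).

Steps most likely to fail:

Step 16 (ring closure). Risks are oligomerisation at the ten-membered ring size, the wrong face at C7, or a trans lactone. Fallback, setting out from 8 and coming back at 23, reverses the order of the ring closures. Diol 8 is silylated at the primary hydroxyl (TBSCl, imidazole) to silyl ether F2, acylated with furan-3-carbonyl chloride to furoate F3, and freed of its PMB group with DDQ to alcohol F4. Dess–Martin oxidation gives aldehyde F5, the vinylalumination of step 14 gives hydroxy ester F6, and NBS/Me2S gives allylic bromide F7. F7 is then joined with (2Z)-3-iodobut-2-enal F8 (from 3 with MnO2) in an intermolecular CrCl2 Barbier reaction, whose unconstrained chair transition state gives cis-lactone F9. HF·pyridine gives alcohol F10 and Dess–Martin oxidation gives aldehyde F11. The carbocycle is closed at C3–C4 by an intramolecular Nozaki–Hiyama–Kishi reaction (CrCl2, NiCl2 cat., DMSO, high dilution) to macrocyclic allylic alcohol F12; here C3 is set only by the ring. Shi epoxidation of F12 under the conditions of step 11 gives 23.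

Step 14 (acrylate introduction on the dialdehyde). Risks are attack at the enal, reduction by residual hydride, or furoyl migration. Fallback, setting out from 17 and coming back at 18: the stoichiometric alane is replaced by the amine-catalysed Morita–Baylis–Hillman reaction (methyl acrylate, DABCO, dioxane/water, rt). It relies on the conjugated, β,β-disubstituted enal being a much poorer electrophile for the ammonium enolate than the α-acyloxy aldehyde. No new isolated compound is made (F0).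

Step 9 (C3 by reduction of the skipped Z-enone). Risks are low selectivity or migration of the C1=C10 alkene at the ketone stage. Fallback, setting out from 9 and coming back at 13: C3 is set when C3–C4 is formed. Aldehyde 9 is acylated with furan-3-carbonyl chloride (pyridine, 0 °C) to aldehyde furoate F1. F1 is coupled with 4 in a catalytic asymmetric Nozaki–Hiyama–Kishi reaction (CrCl2 with a Kishi-type chiral oxazoline sulfonamide ligand, NiCl2 cat., Mn, Cp2ZrCl2, MeCN), the ligand antipode being chosen to give the 3S alcohol 13. This bypasses 10–12.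

**Further compounds**
F1 | step 9 | (2R,4E)-1-[(4-methoxybenzyl)oxy]-4-methyl-7-oxohept-4-en-2-yl furan-3-carboxylate | C/C(=C\CC=O)C[C@@H](OC(=O)c1ccoc1)COCc1ccc(OC)cc1
F0 | step 14 | none | none
F2 | step 16 | (2R,4E)-7-[(tert-butyldimethylsilyl)oxy]-1-[(4-methoxybenzyl)oxy]-4-methylhept-4-en-2-ol | C/C(=C\CCO[Si](C)(C)C(C)(C)C)C[C@@H](O)COCc1ccc(OC)cc1
F3 | step 16 | (2R,4E)-7-[(tert-butyldimethylsilyl)oxy]-1-[(4-methoxybenzyl)oxy]-4-methylhept-4-en-2-yl furan-3-carboxylate | C/C(=C\CCO[Si](C)(C)C(C)(C)C)C[C@@H](OC(=O)c1ccoc1)COCc1ccc(OC)cc1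
F4 | step 16 | (2R,4E)-7-[(tert-butyldimethylsilyl)oxy]-1-hydroxy-4-methylhept-4-en-2-yl furan-3-carboxylate | C/C(=C\CCO[Si](C)(C)C(C)(C)C)C[C@@H](OC(=O)c1ccoc1)CO
F5 | step 16 | (2R,4E)-7-[(tert-butyldimethylsilyl)oxy]-4-methyl-1-oxohept-4-en-2-yl furan-3-carboxylate | C/C(=C\CCO[Si](C)(C)C(C)(C)C)C[C@@H](OC(=O)c1ccoc1)C=O
F6 | step 16 | methyl (4R,6E)-9-[(tert-butyldimethylsilyl)oxy]-4-(furan-3-carbonyloxy)-3-hydroxy-6-methyl-2-methylidenenon-6-enoate, C3 epimers | C/C(=C\CCO[Si](C)(C)C(C)(C)C)C[C@@H](OC(=O)c1ccoc1)C(O)C(=C)C(=O)OC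
F7 | step 16 | methyl (2Z,4R,6E)-2-(bromomethyl)-9-[(tert-butyldimethylsilyl)oxy]-4-(furan-3-carbonyloxy)-6-methylnona-2,6-dienoate | C/C(=C\CCO[Si](C)(C)C(C)(C)C)C[C@@H](OC(=O)c1ccoc1)/C=C(/C(=O)OC)CBr
F8 | step 16 | (2Z)-3-iodobut-2-enal | C/C(I)=C/C=O
F9 | step 16 | (1R,3E)-6-[(tert-butyldimethylsilyl)oxy]-1-{(2R,3R)-2-[(1Z)-2-iodoprop-1-en-1-yl]-4-methylidene-5-oxooxolan-3-yl}-3-methylhex-3-en-1-yl furan-3-carboxylate (cis lactone) | C=C1C(=O)O[C@@H](/C=C(/C)I)[C@H]1[C@H](OC(=O)c2ccoc2)C/C(C)=C/CCO[Si](C)(C)C(C)(C)C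
F10 | step 16 | (1R,3E)-6-hydroxy-1-{(2R,3R)-2-[(1Z)-2-iodoprop-1-en-1-yl]-4-methylidene-5-oxooxolan-3-yl}-3-methylhex-3-en-1-yl furan-3-carboxylate | C=C1C(=O)O[C@@H](/C=C(/C)I)[C@H]1[C@H](OC(=O)c2ccoc2)C/C(C)=C/CCO
F11 | step 16 | (1R,3E)-1-{(2R,3R)-2-[(1Z)-2-iodoprop-1-en-1-yl]-4-methylidene-5-oxooxolan-3-yl}-3-methyl-6-oxohex-3-en-1-yl furan-3-carboxylate | C=C1C(=O)O[C@@H](/C=C(/C)I)[C@H]1[C@H](OC(=O)c2ccoc2)C/C(C)=C/CC=O
F12 | step 16 | (1(10)E,3S,4Z,6S,7R,8R)-8-(furan-3-carbonyloxy)-3-hydroxygermacra-1(10),4,11(13)-trien-12,6-olide | C=C1C(=O)O[C@H]2/C=C(/C)[C@@H](O)C/C=C(\C)C[C@@H](OC(=O)c3ccoc3)[C@@H]12
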